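**Retrosynthetic overview**

1. The last C=C bond is cut by a Horner–Wadsworth–Emmons disconnection into neopentyl aldehyde 33 and phosphonate 38 (coumarin A, from 2-methylresorcinol). The pyranone ring of coumarin B is cut back to phenol 26 (ortho-formylation, Wittig lactonisation).
2. The feature the route rests on: in coumarin B, C8 carries the cyclohexene carbon next to the quaternary centre and sits between the oxygen-bearing C7 and C8a, a 2-substituted resorcinol. This benzene ring is therefore grown on the core from siloxyalkyne 18 and the vinylketene of cyclobutenone 21 (C8–C8a and C6–C7, then C4a–C8a by electrocyclisation), so the crowded aryl–C bond is never made by coupling.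
3. Siloxyalkyne 18 comes from terminal alkyne 15 by acetylide oxidation. The cyclohexene core comes from an oxazolidinone-controlled Diels–Alder reaction of dienyne 5 with acrylimide 8, then enolate methylation anti to the alkynyl group.
4. Ring order: cyclohexene (Diels–Alder), benzene ring of coumarin B (benzannulation), pyranone ring of coumarin B (lactonisation); coumarin A is made apart and joined last.

Key step: step 13

Remark: the C1 carboxyl group is carried through the key step as a silyl-protected carbinol, because a methyl ester cis to the new phenol would lactonise onto it under the basic formylation conditions and could not be reduced selectively once the coumarin lactone is present.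

**Route**

Step 1
Reactants: 1 (triisopropylsilyl)acetylene; 2 (E)-1,2-dichloroethene
Product: 3 (E)-(4-chlorobut-3-en-1-yn-1-yl)triisopropylsilane
Conditions: Pd(PPh3)4 (cat.), CuI (cat.), n-BuNH2, 2 (5 equiv), Et2O, 23 °C
Reagents that add atoms: none
Why: Sonogashira coupling at one C–Cl bond of the dihaloalkene, held at monocoupling by the excess of 2 and proceeding with retention of the E geometry.

Step 2
Reactants: 3 (E)-(4-chlorobut-3-en-1-yn-1-yl)triisopropylsilane; 4 isopropenylmagnesium bromide
Product: 5 (E)-triisopropyl(5-methylhexa-3,5-dien-1-yn-1-yl)silane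
Conditions: Pd(PPh3)4 (cat.), THF, 0 → 23 °C
Reagents that add atoms: none
Why: Kumada coupling of the alkyne-activated vinyl chloride with retention of alkene geometry gives the 1-alkynyl-3-methyl diene.

Step 3
Reactants: 6 (R)-4-benzyl-1,3-oxazolidin-2-one; 7 acryloyl chloride
Product: 8 (R)-3-acryloyl-4-benzyl-1,3-oxazolidin-2-one
Conditions: n-BuLi, THF, −78 °C; then 7, −78 → 0 °C
Reagents that add atoms: none
Why: N-acylation of the lithiated oxazolidinone by the acid chloride, run cold to hold back polymerisation of the acrylimide.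

Step 4
Reactants: 5 (E)-triisopropyl(5-methylhexa-3,5-dien-1-yn-1-yl)silane; 8 (R)-3-acryloyl-4-benzyl-1,3-oxazolidin-2-one
Product: 9 (R)-4-benzyl-3-{[(1S,2R)-4-methyl-2-[(triisopropylsilyl)ethynyl]cyclohex-3-en-1-yl]carbonyl}-1,3-oxazolidin-2-one
Conditions: Et2AlCl (1.4 equiv), CH2Cl2, −78 → −40 °C
Reagents that add atoms: none
Why: Auxiliary-controlled, Lewis acid promoted Diels–Alder reaction in which the aluminium chelate fixes the s-cis acrylimide, the diene adds endo to the face opposite the benzyl group, and the 1-alkynyl and 3-methyl groups both direct the acyl-bearing carbon next to the alkynyl-bearing carbon, which sets C2 as R with C1 cis to it.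

Step 5
Reactants: 9 (R)-4-benzyl-3-{[(1S,2R)-4-methyl-2-[(triisopropylsilyl)ethynyl]cyclohex-3-en-1-yl]carbonyl}-1,3-oxazolidin-2-one
Product: 10 methyl (1S,2R)-4-methyl-2-[(triisopropylsilyl)ethynyl]cyclohex-3-ene-1-carboxylate
Conditions: NaOMe, MeOH–THF, 0 °C
Reagents that add atoms: sodium methoxide, [Na+].[O-]C
Why: Transesterification by methoxide attack at the exocyclic imide carbonyl releases auxiliary 6 for reuse; epimerisation at C1 would be harmless because step 6 planarises that carbon, and C2 is not acidic under these conditions.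

Step 6
Reactants: 10 methyl (1S,2R)-4-methyl-2-[(triisopropylsilyl)ethynyl]cyclohex-3-ene-1-carboxylate
Product: 12 methyl (1S,2R)-1,4-dimethyl-2-[(triisopropylsilyl)ethynyl]cyclohex-3-ene-1-carboxylate, via lithium enolate 11 (not isolated)
Conditions: LiN(i-Pr)2, THF, −78 °C; then MeI, −78 → 0 °C
Reagents that add atoms: iodomethane, CI
Why: Ester enolate alkylation in which allylic 1,3-strain with the enolate oxygen holds the C2 alkynyl group pseudoaxial, so iodomethane should enter C1 from the opposite face and set the quaternary centre with methyl trans to alkynyl (ester cis), as in alkylations of 2-substituted cyclohexanecarboxylate enolates.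

Step 7
Reactants: 12 methyl (1S,2R)-1,4-dimethyl-2-[(triisopropylsilyl)ethynyl]cyclohex-3-ene-1-carboxylate
Product: 13 [(1S,2R)-1,4-dimethyl-2-[(triisopropylsilyl)ethynyl]cyclohex-3-en-1-yl]methanol
Conditions: LiAlH4, THF, 0 °C
Reagents that add atoms: none
Why: Hydride reduction of the neopentyl ester to the primary alcohol; the silylalkyne and the trisubstituted alkene are inert to LiAlH4 at this temperature.

Step 8
Reactants: 13 [(1S,2R)-1,4-dimethyl-2-[(triisopropylsilyl)ethynyl]cyclohex-3-en-1-yl]methanol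
Product: 14 [(1S,2S)-2-ethynyl-1,4-dimethylcyclohex-3-en-1-yl]methanol
Conditions: Bu4NF, THF, 23 °C
Reagents that add atoms: none
Why: Fluoride-induced protodesilylation of the C(sp)–Si bond frees the terminal alkyne.

Step 9
Reactants: 14 [(1S,2S)-2-ethynyl-1,4-dimethylcyclohex-3-en-1-yl]methanol
Product: 15 tert-butyl{[(1S,2S)-2-ethynyl-1,4-dimethylcyclohex-3-en-1-yl]methoxy}dimethylsilane
Conditions: t-BuMe2SiCl, imidazole, DMF, 23 °C
Reagents that add atoms: tert-butyldimethylsilyl chloride, CC(C)(C)[Si](C)(C)Cl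
Why: Silylation of the primary alcohol masks the C1 carbinol through the acetylide chemistry and the benzannulation, and lets one fluoride treatment free it later.

Step 10
Reactants: 15 tert-butyl{[(1S,2S)-2-ethynyl-1,4-dimethylcyclohex-3-en-1-yl]methoxy}dimethylsilane
Product: 18 tert-butyl{[(1S,2R)-1,4-dimethyl-2-{[(triisopropylsilyl)oxy]ethynyl}cyclohex-3-en-1-yl]methoxy}dimethylsilane, via lithium acetylide 16 (not isolated), via lithium ynolate 17 (not isolated)
Conditions: n-BuLi, THF, −78 °C; LiOO-t-Bu (from t-BuOOH and LiN(SiMe3)2, THF, −78 °C), −78 → 0 °C; then i-Pr3SiOTf, −78 → 0 °C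
Reagents that add atoms: tert-butyl hydroperoxide, CC(C)(C)OO; triisopropylsilyl trifluoromethanesulfonate, CC(C)[Si](OS(=O)(=O)C(F)(F)F)(C(C)C)C(C)C
Why: Deprotonation to the lithium acetylide, electrophilic oxygen transfer from lithium tert-butyl peroxide to give the ynolate, and O-silylation by the bulky silyl triflate, the established way from terminal alkynes to 1-siloxyalkynes.

Step 11
Reactants: 19 3-oxocyclobutane-1-carboxylic acid
Product: 20 3-bromocyclobutan-1-one
Conditions: HgO, Br2, MgSO4, CH2Cl2, reflux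
Reagents that add atoms: bromine, BrBr
Why: Hunsdiecker-type bromodecarboxylation (Cristol–Firth variant) replaces the carboxyl group by bromine through an alkyl radical.

Step 12
Reactants: 20 3-bromocyclobutan-1-one
Product: 21 cyclobut-2-en-1-one
Conditions: n-Bu3N, 23 °C; then distillation into a cold trap under reduced pressure
Reagents that add atoms: none
Why: Amine-induced β-elimination of HBr from the β-bromo ketone gives the strained enone, which is used at once as a cold solution.

Step 13
Reactants: 18 tert-butyl{[(1S,2R)-1,4-dimethyl-2-{[(triisopropylsilyl)oxy]ethynyl}cyclohex-3-en-1-yl]methoxy}dimethylsilane; 21 cyclobut-2-en-1-one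
Product: 26 2-[(1R,6S)-6-{[(tert-butyldimethylsilyl)oxy]methyl}-3,6-dimethylcyclohex-2-en-1-yl]-3-[(triisopropylsilyl)oxy]phenol, via vinylketene 22 (not isolated), via 2-vinylcyclobutenone 23 (not isolated), via dienylketene 24 (not isolated), via cyclohexa-2,4-dienone 25 (not isolated)
Conditions: 21 (2.5 equiv, in portions), toluene, sealed tube, 80 °C, then 110 °C
Reagents that add atoms: none
Why: Heating opens cyclobutenone 21 by four-electron electrocyclic cleavage to vinylketene 22, whose carbonyl carbon is attacked by the oxygen-remote, nucleophilic alkyne carbon of 18 in a polar [2+2] cycloaddition that gives 23 and forms the C8–C8a and C6–C7 bonds of coumarin B. Four-electron conrotatory opening of 23 gives dienylketene 24, and the benzene ring is closed by six-electron disrotatory electrocyclisation (C4a–C8a bond) to dienone 25, which tautomerises to phenol 26. This is the Danheiser benzannulation of a cyclobutenone with a siloxyalkyne, which gives resorcinol monosilyl ethers. No stereocentre is formed, and the neutral thermal conditions leave the propargylic centre and the quaternary centre of the cyclohexene untouched. The step needs regioselectivity in the ketene–alkyne cycloaddition, which the polarisation of the ynol ether secures so that the cyclohexenyl-bearing carbon ends between the phenol and the silyl ether, and it needs the ketene to choose the alkyne over the ring alkene, which the nucleophilicity of the ynol ether secures.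

Step 14
Reactants: 26 2-[(1R,6S)-6-{[(tert-butyldimethylsilyl)oxy]methyl}-3,6-dimethylcyclohex-2-en-1-yl]-3-[(triisopropylsilyl)oxy]phenol
Product: 28 3-[(1R,6S)-6-{[(tert-butyldimethylsilyl)oxy]methyl}-3,6-dimethylcyclohex-2-en-1-yl]-2-hydroxy-4-[(triisopropylsilyl)oxy]benzaldehyde, via salicyl alcohol 27 (not isolated)
Conditions: MgCl2, Et3N, (CH2O)n, MeCN, reflux
Reagents that add atoms: paraformaldehyde (formaldehyde), C=O
Why: Casnati–Skattebøl ortho-formylation, in which the magnesium phenoxide delivers formaldehyde to the only free ortho position (C4a of coumarin B) and the hydroxymethyl intermediate is oxidised by hydride transfer to a second formaldehyde.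

Step 15
Reactants: 28 3-[(1R,6S)-6-{[(tert-butyldimethylsilyl)oxy]methyl}-3,6-dimethylcyclohex-2-en-1-yl]-2-hydroxy-4-[(triisopropylsilyl)oxy]benzaldehyde
Product: 30 8-[(1R,6S)-6-{[(tert-butyldimethylsilyl)oxy]methyl}-3,6-dimethylcyclohex-2-en-1-yl]-7-[(triisopropylsilyl)oxy]-2H-chromen-2-one, via E-cinnamate ester 29 (not isolated)
Conditions: Ph3P=CHCO2Et, PhNEt2, reflux
Reagents that add atoms: ethyl (triphenylphosphoranylidene)acetate, CCOC(=O)C=P(c1ccccc1)(c1ccccc1)c1ccccc1
Why: Wittig olefination of the salicylaldehyde, followed at this temperature by E to Z isomerisation of the cinnamate and lactonisation with loss of ethanol, closes the pyranone ring of coumarin B.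

Step 16
Reactants: 30 8-[(1R,6S)-6-{[(tert-butyldimethylsilyl)oxy]methyl}-3,6-dimethylcyclohex-2-en-1-yl]-7-[(triisopropylsilyl)oxy]-2H-chromen-2-one
Product: 31 7-hydroxy-8-[(1R,6S)-6-(hydroxymethyl)-3,6-dimethylcyclohex-2-en-1-yl]-2H-chromen-2-one
Conditions: Bu4NF, THF, 0 → 23 °C
Reagents that add atoms: none
Why: Fluoride cleaves the aryl triisopropylsilyl ether and the primary tert-butyldimethylsilyl ether in one operation under conditions the coumarin lactone tolerates.

Step 17
Reactants: 31 7-hydroxy-8-[(1R,6S)-6-(hydroxymethyl)-3,6-dimethylcyclohex-2-en-1-yl]-2H-chromen-2-one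
Product: 32 8-[(1R,6S)-6-(hydroxymethyl)-3,6-dimethylcyclohex-2-en-1-yl]-7-methoxy-2H-chromen-2-one
Conditions: MeI, K2CO3, acetone, 23 °C
Reagents that add atoms: iodomethane, CI
Why: Williamson etherification in which only the acidic 7-hydroxycoumarin phenol is deprotonated by K2CO3, so the neopentyl alcohol stays free.

Step 18
Reactants: 32 8-[(1R,6S)-6-(hydroxymethyl)-3,6-dimethylcyclohex-2-en-1-yl]-7-methoxy-2H-chromen-2-one
Product: 33 (1S,2S)-2-(7-methoxy-2-oxo-2H-chromen-8-yl)-1,4-dimethylcyclohex-3-ene-1-carbaldehyde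
Conditions: Dess–Martin periodinane, NaHCO3, CH2Cl2, 23 °C
Reagents that add atoms: none
Why: Dess–Martin oxidation of the primary alcohol to the aldehyde, which has no α-hydrogen and cannot epimerise, without touching the lactone that a hydride route from an ester would endanger.

Step 19
Reactants: 34 2-methylresorcinol
Product: 35 7-hydroxy-8-methyl-2H-chromen-2-one
Conditions: malic acid, conc. H2SO4, 100 °C
Reagents that add atoms: malic acid, OC(CC(=O)O)C(=O)O
Why: Pechmann condensation, in which the three-carbon aldehyde acid released from malic acid in H2SO4 attacks the ring position ortho to one hydroxyl and para to the other and then lactonises.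

Step 20
Reactants: 35 7-hydroxy-8-methyl-2H-chromen-2-one
Product: 36 7-methoxy-8-methyl-2H-chromen-2-one
Conditions: MeI, K2CO3, acetone, reflux
Reagents that add atoms: iodomethane, CI
Why: Williamson etherification of the phenol.

Step 21
Reactants: 36 7-methoxy-8-methyl-2H-chromen-2-one
Product: 37 8-(bromomethyl)-7-methoxy-2H-chromen-2-one
Conditions: NBS, AIBN (cat.), PhCF3, reflux
Reagents that add atoms: N-bromosuccinimide, O=C1CCC(=O)N1Br
Why: Wohl–Ziegler radical bromination at the only benzylic position.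

Step 22
Reactants: 37 8-(bromomethyl)-7-methoxy-2H-chromen-2-one
Product: 38 diethyl [(7-methoxy-2-oxo-2H-chromen-8-yl)methyl]phosphonate
Conditions: P(OEt)3, 130 °C
Reagents that add atoms: triethyl phosphite, CCOP(OCC)OCC
Why: Michaelis–Arbuzov reaction of the benzylic bromide.

Step 23
Reactants: 33 (1S,2S)-2-(7-methoxy-2-oxo-2H-chromen-8-yl)-1,4-dimethylcyclohex-3-ene-1-carbaldehyde; 38 diethyl [(7-methoxy-2-oxo-2H-chromen-8-yl)methyl]phosphonate
Product: 39 7-methoxy-8-[(E)-2-[(1R,2R)-2-(7-methoxy-2-oxo-2H-chromen-8-yl)-1,4-dimethylcyclohex-3-en-1-yl]ethenyl]-2H-chromen-2-one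
Conditions: NaN(SiMe3)2, THF, −78 → 23 °C
Reagents that add atoms: none
Why: Horner–Wadsworth–Emmons olefination of the non-enolisable aldehyde with the benzylic phosphonate anion, which should give the E alkene through the equilibrated adduct; the hindered amide base is chosen to spare both lactones.

**Compound list**

1 | (triisopropylsilyl)acetylene | C#C[Si](C(C)C)(C(C)C)C(C)C | starting material
2 | (E)-1,2-dichloroethene | Cl/C=C/Cl | starting material
3 | (E)-(4-chlorobut-3-en-1-yn-1-yl)triisopropylsilane | Cl/C=C/C#C[Si](C(C)C)(C(C)C)C(C)C | intermediate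
4 | isopropenylmagnesium bromide | CC(=C)[Mg]Br | starting material
5 | (E)-triisopropyl(5-methylhexa-3,5-dien-1-yn-1-yl)silane | CC(=C)/C=C/C#C[Si](C(C)C)(C(C)C)C(C)C | intermediate
6 | (R)-4-benzyl-1,3-oxazolidin-2-one | O=C1N[C@H](Cc2ccccc2)CO1 | starting material
7 | acryloyl chloride | C=CC(=O)Cl | starting material
8 | (R)-3-acryloyl-4-benzyl-1,3-oxazolidin-2-one | C=CC(=O)N1[C@H](Cc2ccccc2)COC1=O | intermediate
9 | (R)-4-benzyl-3-{[(1S,2R)-4-methyl-2-[(triisopropylsilyl)ethynyl]cyclohex-3-en-1-yl]carbonyl}-1,3-oxazolidin-2-one | O=C([C@H]1CCC(C)=C[C@H]1C#C[Si](C(C)C)(C(C)C)C(C)C)N2[C@H](Cc3ccccc3)COC2=O | intermediate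
10 | methyl (1S,2R)-4-methyl-2-[(triisopropylsilyl)ethynyl]cyclohex-3-ene-1-carboxylate | COC(=O)[C@H]1CCC(C)=C[C@H]1C#C[Si](C(C)C)(C(C)C)C(C)C | intermediate
11 | lithium enolate of ester 10 | COC(O[Li])=C1CCC(C)=C[C@H]1C#C[Si](C(C)C)(C(C)C)C(C)C | intermediate
12 | methyl (1S,2R)-1,4-dimethyl-2-[(triisopropylsilyl)ethynyl]cyclohex-3-ene-1-carboxylate | COC(=O)[C@@]1(C)CCC(C)=C[C@H]1C#C[Si](C(C)C)(C(C)C)C(C)C | intermediate
13 | [(1S,2R)-1,4-dimethyl-2-[(triisopropylsilyl)ethynyl]cyclohex-3-en-1-yl]methanol | OC[C@@]1(C)CCC(C)=C[C@H]1C#C[Si](C(C)C)(C(C)C)C(C)C | intermediate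
14 | [(1S,2S)-2-ethynyl-1,4-dimethylcyclohex-3-en-1-yl]methanol | OC[C@@]1(C)CCC(C)=C[C@H]1C#C | intermediate
15 | tert-butyl{[(1S,2S)-2-ethynyl-1,4-dimethylcyclohex-3-en-1-yl]methoxy}dimethylsilane | CC(C)(C)[Si](C)(C)OC[C@@]1(C)CCC(C)=C[C@H]1C#C | intermediate
16 | lithium acetylide of alkyne 15 | CC(C)(C)[Si](C)(C)OC[C@@]1(C)CCC(C)=C[C@H]1C#C[Li] | intermediate
17 | lithium ynolate derived from 16 | CC(C)(C)[Si](C)(C)OC[C@@]1(C)CCC(C)=C[C@H]1C#CO[Li] | intermediate
18 | tert-butyl{[(1S,2R)-1,4-dimethyl-2-{[(triisopropylsilyl)oxy]ethynyl}cyclohex-3-en-1-yl]methoxy}dimethylsilane (siloxyalkynyl cis to the silyloxymethyl group) | CC(C)(C)[Si](C)(C)OC[C@@]1(C)CCC(C)=C[C@H]1C#CO[Si](C(C)C)(C(C)C)C(C)C | intermediate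
19 | 3-oxocyclobutane-1-carboxylic acid | O=C1CC(C(=O)O)C1 | starting material
20 | 3-bromocyclobutan-1-one | O=C1CC(Br)C1 | intermediate
21 | cyclobut-2-en-1-one | O=C1CC=C1 | intermediate
22 | buta-1,3-dien-1-one (vinylketene) | C=CC=C=O | intermediate
23 | 2-[(1R,6S)-6-{[(tert-butyldimethylsilyl)oxy]methyl}-3,6-dimethylcyclohex-2-en-1-yl]-3-[(triisopropylsilyl)oxy]-4-vinylcyclobut-2-en-1-one | CC(C)(C)[Si](C)(C)OC[C@@]1(C)CCC(C)=C[C@H]1C2=C(O[Si](C(C)C)(C(C)C)C(C)C)C(C=C)C2=O | intermediate
24 | (3E)-2-[(1R,6S)-6-{[(tert-butyldimethylsilyl)oxy]methyl}-3,6-dimethylcyclohex-2-en-1-yl]-3-[(triisopropylsilyl)oxy]hexa-1,3,5-trien-1-one | CC(C)(C)[Si](C)(C)OC[C@@]1(C)CCC(C)=C[C@H]1C(=C=O)/C(O[Si](C(C)C)(C(C)C)C(C)C)=C\C=C | intermediate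
25 | 2-[(1R,6S)-6-{[(tert-butyldimethylsilyl)oxy]methyl}-3,6-dimethylcyclohex-2-en-1-yl]-3-[(triisopropylsilyl)oxy]cyclohexa-2,4-dien-1-one | CC(C)(C)[Si](C)(C)OC[C@@]1(C)CCC(C)=C[C@H]1C2=C(O[Si](C(C)C)(C(C)C)C(C)C)C=CCC2=O | intermediate
26 | 2-[(1R,6S)-6-{[(tert-butyldimethylsilyl)oxy]methyl}-3,6-dimethylcyclohex-2-en-1-yl]-3-[(triisopropylsilyl)oxy]phenol | CC(C)(C)[Si](C)(C)OC[C@@]1(C)CCC(C)=C[C@H]1c2c(O[Si](C(C)C)(C(C)C)C(C)C)cccc2O | intermediate
27 | 2-[(1R,6S)-6-{[(tert-butyldimethylsilyl)oxy]methyl}-3,6-dimethylcyclohex-2-en-1-yl]-6-(hydroxymethyl)-3-[(triisopropylsilyl)oxy]phenol | CC(C)(C)[Si](C)(C)OC[C@@]1(C)CCC(C)=C[C@H]1c2c(O[Si](C(C)C)(C(C)C)C(C)C)ccc(CO)c2O | intermediate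
28 | 3-[(1R,6S)-6-{[(tert-butyldimethylsilyl)oxy]methyl}-3,6-dimethylcyclohex-2-en-1-yl]-2-hydroxy-4-[(triisopropylsilyl)oxy]benzaldehyde | CC(C)(C)[Si](C)(C)OC[C@@]1(C)CCC(C)=C[C@H]1c2c(O[Si](C(C)C)(C(C)C)C(C)C)ccc(C=O)c2O | intermediate
29 | ethyl (E)-3-{3-[(1R,6S)-6-{[(tert-butyldimethylsilyl)oxy]methyl}-3,6-dimethylcyclohex-2-en-1-yl]-2-hydroxy-4-[(triisopropylsilyl)oxy]phenyl}prop-2-enoate | CC(C)(C)[Si](C)(C)OC[C@@]1(C)CCC(C)=C[C@H]1c2c(O[Si](C(C)C)(C(C)C)C(C)C)ccc(/C=C/C(=O)OCC)c2O | intermediate
30 | 8-[(1R,6S)-6-{[(tert-butyldimethylsilyl)oxy]methyl}-3,6-dimethylcyclohex-2-en-1-yl]-7-[(triisopropylsilyl)oxy]-2H-chromen-2-one | CC(C)(C)[Si](C)(C)OC[C@@]1(C)CCC(C)=C[C@H]1c2c(O[Si](C(C)C)(C(C)C)C(C)C)ccc3ccc(=O)oc23 | intermediate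
31 | 7-hydroxy-8-[(1R,6S)-6-(hydroxymethyl)-3,6-dimethylcyclohex-2-en-1-yl]-2H-chromen-2-one | OC[C@@]1(C)CCC(C)=C[C@H]1c2c(O)ccc3ccc(=O)oc23 | intermediate
32 | 8-[(1R,6S)-6-(hydroxymethyl)-3,6-dimethylcyclohex-2-en-1-yl]-7-methoxy-2H-chromen-2-one | OC[C@@]1(C)CCC(C)=C[C@H]1c2c(OC)ccc3ccc(=O)oc23 | intermediate
33 | (1S,2S)-2-(7-methoxy-2-oxo-2H-chromen-8-yl)-1,4-dimethylcyclohex-3-ene-1-carbaldehyde | O=C[C@@]1(C)CCC(C)=C[C@H]1c2c(OC)ccc3ccc(=O)oc23 | intermediate
34 | 2-methylresorcinol | Cc1c(O)cccc1O | starting material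
35 | 7-hydroxy-8-methyl-2H-chromen-2-one | Cc1c(O)ccc2ccc(=O)oc12 | intermediate
36 | 7-methoxy-8-methyl-2H-chromen-2-one | COc1ccc2ccc(=O)oc2c1C | intermediate
37 | 8-(bromomethyl)-7-methoxy-2H-chromen-2-one | COc1ccc2ccc(=O)oc2c1CBr | intermediate
38 | diethyl [(7-methoxy-2-oxo-2H-chromen-8-yl)methyl]phosphonate | CCOP(=O)(OCC)Cc1c(OC)ccc2ccc(=O)oc12 | intermediate
39 | 7-methoxy-8-[(E)-2-[(1R,2R)-2-(7-methoxy-2-oxo-2H-chromen-8-yl)-1,4-dimethylcyclohex-3-en-1-yl]ethenyl]-2H-chromen-2-one (CNP0156435.1) | COc1ccc2ccc(=O)oc2c1/C=C/[C@@]1(C)CCC(C)=C[C@H]1c1c(OC)ccc2ccc(=O)oc12 | target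

**Step count and risks**

Total step count: 23. Longest linear sequence: 16 steps (steps 1, 2, 4 to 10, 13 to 18 and 23).

Steps most likely to fail:

Step 13 (key step). Cyclobutenone may polymerise at the temperature needed for its ring opening, and capture of the vinylketene by the hindered alkyne may be slow enough for 1,3-silyl migration of the siloxyalkyne to a silylketene to compete. Fallback, setting out from 18 and coming back at 26: the same vinylketene is generated photochemically at room temperature instead of thermally. Methyl vinyl ketone is converted by deacylative diazo transfer (LiN(SiMe3)2, CF3CO2CH2CF3; then MsN3, Et3N) into 1-diazobut-3-en-2-one F1. Irradiation of F1 together with 18 (CH2Cl2, 254 nm, 23 °C) triggers a Wolff rearrangement to vinylketene 22, cycloadduct 23 forms in the cold, and brief heating (toluene, 80 °C) carries it on to 26.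

Step 6. Facial selectivity in the methylation of enolate 11 may be poor if the slim alkynyl group does not hold the pseudoaxial position, which would erode the configuration of the quaternary centre. Fallback, setting out from 5 and coming back at 13: the quaternary centre is set in the cycloaddition instead of by alkylation. Diene 5 and methacrolein, under a chiral oxazaborolidinium Lewis acid (proline-derived o-tolyl oxazaborolidine activated by HNTf2, antipode chosen for the 1S,2R product; CH2Cl2, −78 °C), should give (1S,2R)-1,4-dimethyl-2-[(triisopropylsilyl)ethynyl]cyclohex-3-ene-1-carbaldehyde F2 as the endo adduct with formyl cis to alkynyl, to be separated from any exo isomer. Reduction with NaBH4 (MeOH, 0 °C) then gives 13.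

Step 23. Addition of the doubly ortho-substituted benzylic phosphonate anion to the neopentyl aldehyde may be slow, so that base-induced opening of, or conjugate addition to, the coumarin lactones takes over. Fallback, setting out from 33 and coming back at 39: the aryl–vinyl bond is made by a Heck reaction instead of by olefination. Wittig methylenation of 33 (Ph3P=CH2, THF, −78 → 0 °C) gives 8-[(1R,6R)-6-ethenyl-3,6-dimethylcyclohex-2-en-1-yl]-7-methoxy-2H-chromen-2-one F3. 7-Hydroxycoumarin is iodinated (I2, KI, aqueous NH3) to 7-hydroxy-8-iodo-2H-chromen-2-one F4 and methylated (MeI, K2CO3, acetone) to 8-iodo-7-methoxy-2H-chromen-2-one F5. Heck coupling of F3 with F5 (Pd(OAc)2, P(o-tol)3, Et3N, DMF, 100 °C) should give 39 as the E alkene only, because the quaternary carbon offers no second β-hydrogen.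

Further compounds

F1 | step 13 | 1-diazobut-3-en-2-one | C=CC(=O)C=[N+]=[N-]
F2 | step 6 | (1S,2R)-1,4-dimethyl-2-[(triisopropylsilyl)ethynyl]cyclohex-3-ene-1-carbaldehyde | O=C[C@@]1(C)CCC(C)=C[C@H]1C#C[Si](C(C)C)(C(C)C)C(C)C
F3 | step 23 | 8-[(1R,6R)-6-ethenyl-3,6-dimethylcyclohex-2-en-1-yl]-7-methoxy-2H-chromen-2-one | C=C[C@@]1(C)CCC(C)=C[C@H]1c2c(OC)ccc3ccc(=O)oc23
F4 | step 23 | 7-hydroxy-8-iodo-2H-chromen-2-one | Oc1ccc2ccc(=O)oc2c1I
F5 | step 23 | 8-iodo-7-methoxy-2H-chromen-2-one | COc1ccc2ccc(=O)oc2c1I
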